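**Plan**

1. Retrosynthesis: the ring B quinone is taken back to a dibenzyl-protected hydroquinone, ring C is opened at O1–C2 (phenol plus primary alcohol), the alcohol is taken back to a C2 boronate, and the chain is cut at C2–C3 and at C3–C1'.
2. Enabling feature: C3 is a CH carbon whose three carbon neighbours are C1' of ring B, C4 and C2. It can therefore be raised as an α-oxygenated carbenoid carbon on a ring A ethyl chain that takes up first the ring B aryl group and then the C2 methylene from boron.
3. Forward order: ring A aldehyde 1 is elaborated to the 2-arylethyl carbamate 10 (six steps) and ring B quinone 11 to the aryl pinacol boronate 15 (three steps). The two are joined and C2 is added in one flask (step 10) without closing a ring.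
4. Ring C is then closed by O1–C2 Mitsunobu etherification (step 13), and ring B is oxidised to the quinone in the last step.
5. Stereochemistry: the single stereocentre C3 comes from removal of the pro-R hydrogen by s-BuLi/(+)-sparteine. It is relayed by borylation (retention), aryl shift (inversion) and methylene insertion (retention) to the (3S) configuration, and no later step touches C3.

Key step: step 10

Remark and shorthand: the target SMILES corresponds to (3S) in isoflavan numbering (O1, C2, C3, C4, C4a to C8a; ring A = benzo ring, ring C = pyran ring, ring B = C1' to C6'). ArA = 3,4-dimethoxy-2-(methoxymethoxy)-5-(triisopropylsilyloxy)phenyl; ArB = 2,5-bis(benzyloxy)-3,4-dimethoxyphenyl; Cb = N,N-diisopropylcarbamoyl; pin = pinacolato; dppf = 1,1'-bis(diphenylphosphino)ferrocene. (+)-Sparteine is assumed to be bought as the free base.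

**Route**

Step 1
Reactants: 1 2-hydroxy-3,4-dimethoxybenzaldehyde
Product: 3 2,5-dihydroxy-3,4-dimethoxybenzaldehyde, via potassium aryl sulfate 2 (not isolated)
Conditions: K2S2O8, aq KOH, 0 °C to rt; then aq HCl, 80 °C
Reagents that add atoms: potassium peroxodisulfate, [K+].[K+].[O-]S(=O)(=O)OOS(=O)(=O)[O-]
Why: Elbs persulfate oxidation, in which the phenolate attacks a peroxide oxygen through its free para position (C5 of the aldehyde) and acid hydrolysis of sulfate ester 2 then frees the new hydroxyl, a reaction known for salicylaldehydes.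

Step 2
Reactants: 3 2,5-dihydroxy-3,4-dimethoxybenzaldehyde
Product: 4 2-hydroxy-3,4-dimethoxy-5-(triisopropylsilyloxy)benzaldehyde
Conditions: TIPSCl (1.05 equiv), imidazole, DMF, 0 °C
Reagents that add atoms: chlorotriisopropylsilane, CC(C)[Si](Cl)(C(C)C)C(C)C
Why: Site-selective silylation of a phenol, since the 2-hydroxyl is held in a hydrogen bond to the formyl group and is flanked on both sides, so the bulky silyl chloride should react only at the freer 5-hydroxyl.

Step 3
Reactants: 4 2-hydroxy-3,4-dimethoxy-5-(triisopropylsilyloxy)benzaldehyde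
Product: 5 3,4-dimethoxy-2-(methoxymethoxy)-5-(triisopropylsilyloxy)benzaldehyde (ArA–CHO)
Conditions: MOMCl, iPr2NEt, CH2Cl2, 0 °C to rt
Reagents that add atoms: chloromethyl methyl ether, COCCl
Why: Williamson-type O-alkylation of the remaining phenol gives the MOM acetal, which withstands ylide, borane and alkyllithium and can later be removed by acid without loss of silyl or benzyl ethers.

Step 4
Reactants: 5 ArA–CHO
Product: 6 1-ethenyl-3,4-dimethoxy-2-(methoxymethoxy)-5-(triisopropylsilyloxy)benzene (ArA–CH=CH2)
Conditions: Ph3PCH3Br, KOtBu, THF, 0 °C to rt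
Reagents that add atoms: methyltriphenylphosphonium bromide, C[P+](c1ccccc1)(c1ccccc1)c1ccccc1.[Br-]
Why: Wittig methylenation of an aromatic aldehyde by the unstabilised ylide, to which the acetal and the aryl silyl ether are inert.

Step 5
Reactants: 6 ArA–CH=CH2
Product: 8 2-(ArA)ethanol, via B-alkyl-9-BBN adduct 7 (not isolated)
Conditions: 9-BBN, THF, 0 °C to rt; then NaBO3·4H2O, H2O, rt
Reagents that add atoms: sodium perborate tetrahydrate (NaBO3·4H2O), [Na+].[Na+].O[B-]1(O)OO[B-](O)(O)OO1
Why: Brown hydroboration of the styrene with the bulky borane places boron on the terminal carbon, and perborate oxidation of the C–B bond is mild enough to spare the aryl silyl ether.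

Step 6
Reactants: 8 2-(ArA)ethanol; 9 N,N-diisopropylcarbamoyl chloride
Product: 10 2-(ArA)ethyl N,N-diisopropylcarbamate (ArA–CH2–CH2–OCb)
Conditions: Et3N, CH2Cl2, reflux
Reagents that add atoms: N,N-diisopropylcarbamoyl chloride (compound 9), CC(C)N(C(C)C)C(Cl)=O
Why: O-acylation of the primary alcohol by the carbamoyl chloride installs the hindered carbamate that will direct and stabilise lithiation at C3 and later serve as the leaving group.

Step 7
Reactants: 11 2,3-dimethoxy-1,4-benzoquinone
Product: 13 1,4-bis(benzyloxy)-2,3-dimethoxybenzene, via 2,3-dimethoxyhydroquinone 12 (not isolated)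
Conditions: Na2S2O4, Bu4NBr (cat.), THF/H2O, rt; then BnBr, aq KOH, rt
Reagents that add atoms: benzyl bromide, BrCc1ccccc1
Why: Reductive alkylation of a quinone, in which dithionite gives the hydroquinone and phase-transfer Williamson benzylation follows in the same flask so that the air-sensitive diol is never handled.

Step 8
Reactants: 13 1,4-bis(benzyloxy)-2,3-dimethoxybenzene
Product: 14 1,4-bis(benzyloxy)-5-bromo-2,3-dimethoxybenzene (ArB–Br)
Conditions: NBS (1.0 equiv), MeCN, 0 °C to rt
Reagents that add atoms: N-bromosuccinimide, O=C1CCC(=O)N1Br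
Why: Electrophilic aromatic bromination, for which the two open positions of the tetraalkoxybenzene are equivalent and far more activated than the benzyl rings, while the first bromine slows a second substitution.

Step 9
Reactants: 14 ArB–Br
Product: 15 2-[2,5-bis(benzyloxy)-3,4-dimethoxyphenyl]-4,4,5,5-tetramethyl-1,3,2-dioxaborolane (ArB–Bpin)
Conditions: B2pin2, PdCl2(dppf) (cat.), KOAc, 1,4-dioxane, 90 °C
Reagents that add atoms: bis(pinacolato)diboron, CC1(C)OB(B2OC(C)(C)C(C)(C)O2)OC1(C)C
Why: Miyaura borylation, in which oxidative addition of the aryl bromide to zerovalent palladium, acetate-assisted transmetalation from the diboron and reductive elimination give the aryl pinacol boronate without touching the benzyl ethers.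

Step 10
Reactants: 10 ArA–CH2–CH2–OCb; 15 ArB–Bpin; 16 chloroiodomethane
Product: 21 pinacol (2S)-2-(ArB)-3-(ArA)propylboronate (ArA–CH2–CH(ArB)–CH2–Bpin), via lithiated carbamate 17 (not isolated), via aryl boron ate complex 18 (not isolated), via secondary boronate 19 (not isolated), via chloromethyl boron ate complex 20 (not isolated)
Conditions: s-BuLi, (+)-sparteine, Et2O, −78 °C, 5 h; 15 in Et2O, −78 °C, 1 h; MgBr2·OEt2, −78 °C to reflux; then THF, ClCH2I, n-BuLi, −78 °C to rt
Reagents that add atoms: chloroiodomethane (compound 16), ClCI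
Why: s-BuLi bound to (+)-sparteine removes the pro-R hydrogen at C3 next to the carbamate oxygen, and the configurationally stable (R)-lithium compound 17 adds to the boron of 15 with retention to give ate complex 18. On warming with MgBr2·OEt2 the electron-rich ring B aryl group shifts from boron to C3 anti to the departing carbamate (inversion, C3–C1' formed) to give 19, and LiCH2Cl made in the flask from ClCH2I and n-BuLi then adds to boron to give ate complex 20, in which C3 shifts to the CH2 carbon as chloride leaves (retention, C2–C3 formed). The closest known reaction type is the lithiation–borylation of sparteine-complexed lithiated primary alkyl carbamates with aryl pinacol boronates, followed by Matteson homologation with chloromethyllithium. No ring is closed. The one new stereocentre, C3, is set by the chiral diamine in the deprotonation and carried by three stereospecific events (retention, inversion, retention) to the S configuration required by the target. The step needs a choice between the two enantiotopic C3 hydrogens and lithiation at C3 alone: the diamine secures the first, and the carbamate carbonyl, which holds the base next to C3, together with the fully substituted positions ortho to the MOM ether and the poorly directing silyl ether of ring A, secures the second.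

Step 11
Reactants: 21 ArA–CH2–CH(ArB)–CH2–Bpin
Product: 22 (2S)-2-(ArB)-3-(ArA)propan-1-ol
Conditions: NaBO3·4H2O, THF/H2O, rt
Reagents that add atoms: sodium perborate tetrahydrate (NaBO3·4H2O), [Na+].[Na+].O[B-]1(O)OO[B-](O)(O)OO1
Why: Peroxoborate oxidation of the primary C–B bond (boron-to-oxygen 1,2-shift of C2) gives the C2 alcohol, with C3 not a reacting centre and the weakly basic medium sparing the aryl silyl ether.

Step 12
Reactants: 22 (2S)-2-(ArB)-3-(ArA)propan-1-ol
Product: 23 2-[(2S)-2-(ArB)-3-hydroxypropyl]-5,6-dimethoxy-4-(triisopropylsilyloxy)phenol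
Conditions: HCl (cat.), MeOH, 45 °C
Reagents that add atoms: none
Why: Acid-catalysed transacetalisation to methanol removes the MOM group and frees the C8a hydroxyl, while aryl triisopropylsilyl ethers, benzyl ethers and the primary alcohol are stable to dilute methanolic acid.

Step 13
Reactants: 23 2-[(2S)-2-(ArB)-3-hydroxypropyl]-5,6-dimethoxy-4-(triisopropylsilyloxy)phenol
Product: 24 (3S)-3-(ArB)-7,8-dimethoxy-6-(triisopropylsilyloxy)chroman
Conditions: PPh3, DIAD, THF (0.02 M), 0 °C to rt
Reagents that add atoms: none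
Why: Mitsunobu etherification, in which the C8a phenol displaces the oxyphosphonium-activated primary C2 in a 6-exo-tet closure of ring C (the usual isoflavan ring closure), forming O1–C2 and leaving C3 untouched.

Step 14
Reactants: 24 (3S)-3-(ArB)-7,8-dimethoxy-6-(triisopropylsilyloxy)chroman
Product: 25 (3S)-3-(ArB)-7,8-dimethoxychroman-6-ol
Conditions: TBAF, AcOH, THF, 0 °C
Reagents that add atoms: none
Why: Fluoride cleavage of the aryl silyl ether, driven by the Si–F bond, with acetic acid protonating the electron-rich phenoxide at once and the benzyl ethers inert.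

Step 15
Reactants: 25 (3S)-3-(ArB)-7,8-dimethoxychroman-6-ol
Product: 27 5-[(3S)-6-hydroxy-7,8-dimethoxychroman-3-yl]-2,3-dimethoxy-1,4-benzoquinone (CNP0302517.1), via ring B hydroquinone 26 (not isolated)
Conditions: H2 (1 atm), Pd/C, EtOAc, rt; filtration under Ar; then Ag2O (1.1 equiv), Et2O, rt
Reagents that add atoms: none
Why: Hydrogenolysis of the two aryl benzyl ethers frees the ring B hydroquinone, which Ag2O dehydrogenates under neutral conditions to the p-quinone, whereas the ring A phenol, whose para position carries the ring ether oxygen, cannot give a quinone without C–O cleavage, and the neutral medium keeps the C3–H next to the quinone from enolising.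

**Compound list**

1 | 2-hydroxy-3,4-dimethoxybenzaldehyde | COc1ccc(C=O)c(O)c1OC | starting material
2 | potassium 5-formyl-4-hydroxy-2,3-dimethoxyphenyl sulfate (not isolated) | COc1c(OS(=O)(=O)[O-])cc(C=O)c(O)c1OC.[K+] | intermediate
3 | 2,5-dihydroxy-3,4-dimethoxybenzaldehyde | COc1c(O)cc(C=O)c(O)c1OC | intermediate
4 | 2-hydroxy-3,4-dimethoxy-5-(triisopropylsilyloxy)benzaldehyde | COc1c(O[Si](C(C)C)(C(C)C)C(C)C)cc(C=O)c(O)c1OC | intermediate
5 | 3,4-dimethoxy-2-(methoxymethoxy)-5-(triisopropylsilyloxy)benzaldehyde | COCOc1c(C=O)cc(O[Si](C(C)C)(C(C)C)C(C)C)c(OC)c1OC | intermediate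
6 | 1-ethenyl-3,4-dimethoxy-2-(methoxymethoxy)-5-(triisopropylsilyloxy)benzene | COCOc1c(C=C)cc(O[Si](C(C)C)(C(C)C)C(C)C)c(OC)c1OC | intermediate
7 | 9-[2-(ArA)ethyl]-9-borabicyclo[3.3.1]nonane (not isolated) | COCOc1c(CCB2C3CCCC2CCC3)cc(O[Si](C(C)C)(C(C)C)C(C)C)c(OC)c1OC | intermediate
8 | 2-[3,4-dimethoxy-2-(methoxymethoxy)-5-(triisopropylsilyloxy)phenyl]ethanol | COCOc1c(CCO)cc(O[Si](C(C)C)(C(C)C)C(C)C)c(OC)c1OC | intermediate
9 | N,N-diisopropylcarbamoyl chloride | CC(C)N(C(C)C)C(Cl)=O | starting material
10 | 2-[3,4-dimethoxy-2-(methoxymethoxy)-5-(triisopropylsilyloxy)phenyl]ethyl N,N-diisopropylcarbamate | COCOc1c(CCOC(=O)N(C(C)C)C(C)C)cc(O[Si](C(C)C)(C(C)C)C(C)C)c(OC)c1OC | intermediate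
11 | 2,3-dimethoxy-1,4-benzoquinone | COC1=C(OC)C(=O)C=CC1=O | starting material
12 | 2,3-dimethoxybenzene-1,4-diol (not isolated) | COc1c(O)ccc(O)c1OC | intermediate
13 | 1,4-bis(benzyloxy)-2,3-dimethoxybenzene | COc1c(OCc2ccccc2)ccc(OCc2ccccc2)c1OC | intermediate
14 | 1,4-bis(benzyloxy)-5-bromo-2,3-dimethoxybenzene | COc1c(OC)c(OCc2ccccc2)c(Br)cc1OCc1ccccc1 | intermediate
15 | 2-[2,5-bis(benzyloxy)-3,4-dimethoxyphenyl]-4,4,5,5-tetramethyl-1,3,2-dioxaborolane | COc1c(OC)c(OCc2ccccc2)c(B2OC(C)(C)C(C)(C)O2)cc1OCc1ccccc1 | intermediate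
16 | chloroiodomethane | ClCI | starting material
17 | (1R)-1-lithio-2-(ArA)ethyl N,N-diisopropylcarbamate, held as its (+)-sparteine complex (ligand not drawn; not isolated) | COCOc1c(C[C@@H]([Li])OC(=O)N(C(C)C)C(C)C)cc(O[Si](C(C)C)(C(C)C)C(C)C)c(OC)c1OC | intermediate
18 | lithium (ArB)[(1R)-1-(N,N-diisopropylcarbamoyloxy)-2-(ArA)ethyl](pinacolato)borate (not isolated) | COCOc1c(C[C@@H]([B-]2(c3cc(OCc4ccccc4)c(OC)c(OC)c3OCc3ccccc3)OC(C)(C)C(C)(C)O2)OC(=O)N(C(C)C)C(C)C)cc(O[Si](C(C)C)(C(C)C)C(C)C)c(OC)c1OC.[Li+] | intermediate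
19 | 2-[(1S)-1-(ArB)-2-(ArA)ethyl]-4,4,5,5-tetramethyl-1,3,2-dioxaborolane (not isolated) | COCOc1c(C[C@H](B2OC(C)(C)C(C)(C)O2)c2cc(OCc3ccccc3)c(OC)c(OC)c2OCc2ccccc2)cc(O[Si](C(C)C)(C(C)C)C(C)C)c(OC)c1OC | intermediate
20 | lithium (chloromethyl)[(1S)-1-(ArB)-2-(ArA)ethyl](pinacolato)borate (not isolated) | COCOc1c(C[C@H]([B-]2(CCl)OC(C)(C)C(C)(C)O2)c2cc(OCc3ccccc3)c(OC)c(OC)c2OCc2ccccc2)cc(O[Si](C(C)C)(C(C)C)C(C)C)c(OC)c1OC.[Li+] | intermediate
21 | 2-[(2S)-2-(ArB)-3-(ArA)propyl]-4,4,5,5-tetramethyl-1,3,2-dioxaborolane | COCOc1c(C[C@H](CB2OC(C)(C)C(C)(C)O2)c2cc(OCc3ccccc3)c(OC)c(OC)c2OCc2ccccc2)cc(O[Si](C(C)C)(C(C)C)C(C)C)c(OC)c1OC | intermediate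
22 | (2S)-2-[2,5-bis(benzyloxy)-3,4-dimethoxyphenyl]-3-[3,4-dimethoxy-2-(methoxymethoxy)-5-(triisopropylsilyloxy)phenyl]propan-1-ol | COCOc1c(C[C@H](CO)c2cc(OCc3ccccc3)c(OC)c(OC)c2OCc2ccccc2)cc(O[Si](C(C)C)(C(C)C)C(C)C)c(OC)c1OC | intermediate
23 | 2-{(2S)-2-[2,5-bis(benzyloxy)-3,4-dimethoxyphenyl]-3-hydroxypropyl}-5,6-dimethoxy-4-(triisopropylsilyloxy)phenol | Oc1c(C[C@H](CO)c2cc(OCc3ccccc3)c(OC)c(OC)c2OCc2ccccc2)cc(O[Si](C(C)C)(C(C)C)C(C)C)c(OC)c1OC | intermediate
24 | (3S)-3-[2,5-bis(benzyloxy)-3,4-dimethoxyphenyl]-7,8-dimethoxy-6-(triisopropylsilyloxy)chroman | COc1c(OC)c(OCc2ccccc2)c(cc1OCc1ccccc1)[C@H]1COc2c(cc(O[Si](C(C)C)(C(C)C)C(C)C)c(OC)c2OC)C1 | intermediate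
25 | (3S)-3-[2,5-bis(benzyloxy)-3,4-dimethoxyphenyl]-7,8-dimethoxychroman-6-ol | COc1c(OC)c(OCc2ccccc2)c(cc1OCc1ccccc1)[C@H]1COc2c(cc(O)c(OC)c2OC)C1 | intermediate
26 | 2-[(3S)-6-hydroxy-7,8-dimethoxychroman-3-yl]-5,6-dimethoxybenzene-1,4-diol (not isolated) | COc1c(OC)c(O)c(cc1O)[C@H]1COc2c(cc(O)c(OC)c2OC)C1 | intermediate
27 | 5-[(3S)-6-hydroxy-7,8-dimethoxychroman-3-yl]-2,3-dimethoxy-1,4-benzoquinone (CNP0302517.1) | COC1=C(OC)C(=O)C([C@H]2COc3c(cc(O)c(OC)c3OC)C2)=CC1=O | target

**Step count and risks**

Total steps: 15. Longest linear sequence: 12 steps (steps 1 to 6, then 10 to 15).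

Steps most likely to fail, in order of risk:

Step 10. The lithiated carbamate may be captured only slowly by the ortho-substituted aryl boronate at −78 °C, and the lithium and magnesium salts left in the flask may consume the chloromethyl carbenoid before it reaches boron. The fallback sets out from 10 and 14 and returns at 21. It exchanges the roles of the boron partners and runs the sequence in isolated stages. Carbamate 10 would be lithiated with s-BuLi/(+)-sparteine as before and 17 quenched with 2-isopropoxy-4,4,5,5-tetramethyl-1,3,2-dioxaborolane. Work-up and chromatography should give the α-boryl carbamate (1R)-2-(ArA)-1-(4,4,5,5-tetramethyl-1,3,2-dioxaborolan-2-yl)ethyl N,N-diisopropylcarbamate F1. In a second flask bromide 14 would be converted by bromine–lithium exchange (n-BuLi, THF, −78 °C) into [2,5-bis(benzyloxy)-3,4-dimethoxyphenyl]lithium F2. F2 should add to the unhindered boron of F1 to give the same ate complex 18, and warming with MgBr2·OEt2 gives 19 with the same inversion. After isolation of 19, a separate Matteson homologation (ClCH2I, n-BuLi, THF, −78 °C to rt) gives 21. Additions of organometallic reagents to α-carbamoyloxy boronates and the homologation of isolated secondary boronates are both known reactions.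

Step 1. The persulfate hydroxylation may stall at low conversion, because the formyl-substituted phenolate is a weak nucleophile, and the hydroquinone product may be degraded oxidatively in the alkaline medium. The fallback sets out from 11 and returns at 4. It builds the aldehyde onto a ready-made hydroquinone instead of hydroxylating the aldehyde. Quinone 11 would be reduced with Na2S2O4 to hydroquinone 12, which is isolated under argon. Monosilylation of the symmetric diol (TIPSCl, 1 equiv, imidazole, DMF) gives a statistical mixture; the monoether 2,3-dimethoxy-4-(triisopropylsilyloxy)phenol F3 is separated and the rest recycled. Magnesium-mediated ortho-formylation (MgCl2, Et3N, paraformaldehyde, MeCN, reflux) then places the formyl group on the only free position ortho to the phenol and gives 4.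

Step 15. Ag2O may oxidise the free, very electron-rich ring A phenol (phenoxyl radical coupling) alongside the dehydrogenation of the ring B hydroquinone. The fallback sets out from 24 and returns at 27. It keeps the ring A phenol silylated through the oxidation and removes the silyl group last. Hydrogenolysis of 24 (H2, Pd/C, EtOAc) would give 2-[(3S)-7,8-dimethoxy-6-(triisopropylsilyloxy)chroman-3-yl]-5,6-dimethoxybenzene-1,4-diol F4. Ag2O then oxidises F4 to 5-[(3S)-7,8-dimethoxy-6-(triisopropylsilyloxy)chroman-3-yl]-2,3-dimethoxy-1,4-benzoquinone F5. Desilylation of F5 with acetic acid-buffered TBAF (THF, 0 °C), which is not basic enough to attack the quinone, gives 27.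

**Further compounds**

F1 | step 10 | (1R)-2-[3,4-dimethoxy-2-(methoxymethoxy)-5-(triisopropylsilyloxy)phenyl]-1-(4,4,5,5-tetramethyl-1,3,2-dioxaborolan-2-yl)ethyl N,N-diisopropylcarbamate | COCOc1c(C[C@@H](B2OC(C)(C)C(C)(C)O2)OC(=O)N(C(C)C)C(C)C)cc(O[Si](C(C)C)(C(C)C)C(C)C)c(OC)c1OC
F2 | step 10 | [2,5-bis(benzyloxy)-3,4-dimethoxyphenyl]lithium | COc1c(OC)c(OCc2ccccc2)c([Li])cc1OCc1ccccc1
F3 | step 1 | 2,3-dimethoxy-4-(triisopropylsilyloxy)phenol | COc1c(O)ccc(O[Si](C(C)C)(C(C)C)C(C)C)c1OC
F4 | step 15 | 2-[(3S)-7,8-dimethoxy-6-(triisopropylsilyloxy)chroman-3-yl]-5,6-dimethoxybenzene-1,4-diol | COc1c(OC)c(O)c(cc1O)[C@H]1COc2c(cc(O[Si](C(C)C)(C(C)C)C(C)C)c(OC)c2OC)C1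
F5 | step 15 | 5-[(3S)-7,8-dimethoxy-6-(triisopropylsilyloxy)chroman-3-yl]-2,3-dimethoxy-1,4-benzoquinone | COC1=C(OC)C(=O)C([C@H]2COc3c(cc(O[Si](C(C)C)(C(C)C)C(C)C)c(OC)c3OC)C2)=CC1=O
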